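The target is a trans-3,4-dibenzyl-γ-butyrolactone in which C3 and C4 of the lactone ring are the α- and β-carbons of the carbonyl and C5 is a bare OCH2. Both exocyclic bonds, C4–CH2(syringyl) and C3–CH2(trimethoxyphenyl), are therefore traced back to the C3=C4 bond of a butenolide carrying a removable l-menthyloxy group at C5. In one pot, a 2-aryl-2-lithio-1,3-dithiane (the masked, benzyl-protected syringyl CH2 nucleophile) adds to C4 anti to the C5 alkoxy group, and the resulting lithium enolate is benzylated at C3 anti to the new C4 substituent, fixing both stereocentres. Nickel then strips sulfur and benzyl, and hydroxide–borohydride converts the C5 acetal carbon into the lactone CH2O.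

Key step: step 3

Remark: l-menthyl denotes (1R,2S,5R)-2-isopropyl-5-methylcyclohexyl. With the (5R) acetal centre the all-trans adduct is (3R,4R,5R) and leads to the (3R,4R)-lactone, which is the trans configuration written in the target SMILES.

Step 1
Reactants: 1 syringaldehyde (4-hydroxy-3,5-dimethoxybenzaldehyde); 2 benzyl bromide
Product: 3 4-benzyloxy-3,5-dimethoxybenzaldehyde
Conditions: BnBr (1.1 equiv), K2CO3 (1.5 equiv), DMF, 60 °C
Reagents that add atoms: benzyl bromide (2), BrCc1ccccc1
Why: Williamson ether synthesis, in which the phenoxide of 1 (its only acidic site) displaces bromide from the benzylic halide in an SN2 reaction while the aldehyde is inert to carbonate.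

Step 2
Reactants: 3 4-benzyloxy-3,5-dimethoxybenzaldehyde; 4 propane-1,3-dithiol
Product: 5 2-(4-benzyloxy-3,5-dimethoxyphenyl)-1,3-dithiane
Conditions: HS(CH2)3SH (1.1 equiv), BF3·OEt2 (0.2 equiv), CH2Cl2, 0 °C → rt
Reagents that add atoms: propane-1,3-dithiol (4), SCCCS
Why: Lewis-acid-catalysed dithioacetalisation of the aromatic aldehyde is driven by closure of the six-membered 1,3-dithiane and loss of water, and a catalytic amount of BF3·OEt2 at 0 °C to room temperature is too mild to cleave the aryl benzyl or methyl ethers.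

Step 3
Reactants: 5 2-(4-benzyloxy-3,5-dimethoxyphenyl)-1,3-dithiane; 6 (5R)-5-(l-menthyloxy)furan-2(5H)-one; 7 3,4,5-trimethoxybenzyl bromide
Product: 10 (3R,4R,5R)-4-[2-(4-benzyloxy-3,5-dimethoxyphenyl)-1,3-dithian-2-yl]-5-(l-menthyloxy)-3-(3,4,5-trimethoxybenzyl)dihydrofuran-2(3H)-one, via lithiated dithiane 8 (not isolated), via lithium enolate 9 (not isolated)
Conditions: 5 (1.1 equiv), n-BuLi (1.05 equiv), THF, −78 → −20 °C; 6 (1.0 equiv), −78 °C; 7 (1.5 equiv), DMPU, −78 °C → rt; aq NH4Cl
Reagents that add atoms: (5R)-5-(l-menthyloxy)furan-2(5H)-one (6), O=C1C=C[C@H](O[C@@H]2C[C@H](C)CC[C@H]2C(C)C)O1; 3,4,5-trimethoxybenzyl bromide (7), COc1cc(CBr)cc(OC)c1OC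
Why: n-BuLi removes the doubly sulfur-stabilised benzylic proton of 5 to give carbanion 8, which undergoes Michael addition to C4 of butenolide 6 and leaves lithium enolate 9, and 9 is then C-alkylated at C3 by the benzylic bromide 7 in an SN2 reaction, so the C4–C(dithiane) and C3–CH2Ar bonds are made in one flask. The closest known reaction type is the tandem conjugate addition–enolate alkylation of lithiated 2-aryl-1,3-dithianes on 5-alkoxyfuran-2(5H)-ones, that is, Corey–Seebach umpolung combined with enolate trapping. No ring is closed in this step. The (5R) acetal centre bearing the bulky menthyloxy group shields one face of the flat butenolide, so 8 should enter at C4 anti to it (new centre R), and the large dithianyl group at C4 should in turn send the bromide to the opposite face of the enolate at C3 (new centre R), giving the all-trans lactone. The step needs 1,4- over 1,2-addition, which the soft, delocalised and hindered aryl-dithianyl anion in THF at −78 °C secures, and complete C-alkylation of a hindered enolate, which the reactive benzylic bromide in excess and DMPU as lithium-coordinating cosolvent secure. The placement of the two aryl groups is fixed by using the syringyl unit as the nucleophile and the trimethoxyphenyl unit as the electrophile.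

Step 4
Reactants: 10 (3R,4R,5R)-4-[2-(4-benzyloxy-3,5-dimethoxyphenyl)-1,3-dithian-2-yl]-5-(l-menthyloxy)-3-(3,4,5-trimethoxybenzyl)dihydrofuran-2(3H)-one
Product: 11 (3R,4R,5R)-4-(4-hydroxy-3,5-dimethoxybenzyl)-5-(l-menthyloxy)-3-(3,4,5-trimethoxybenzyl)dihydrofuran-2(3H)-one
Conditions: Raney Ni (W-2, large excess), H2 (1 atm), EtOH, 70 °C
Reagents that add atoms: none
Why: Mozingo-type reductive desulfurisation, in which hydrogen-saturated Raney Ni cleaves both C–S bonds of the benzylic dithioketal to leave the C4–CH2–aryl unit and under the same conditions hydrogenolyses the aryl benzyl ether to the free phenol, while the acetal-lactone, the aryl methyl ethers and the three stereocentres, none of which takes part, should stay as they are.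

Step 5
Reactants: 11 (3R,4R,5R)-4-(4-hydroxy-3,5-dimethoxybenzyl)-5-(l-menthyloxy)-3-(3,4,5-trimethoxybenzyl)dihydrofuran-2(3H)-one
Product: 14 (3R,4R)-4-(4-hydroxy-3,5-dimethoxybenzyl)-3-(3,4,5-trimethoxybenzyl)dihydrofuran-2(3H)-one (target), via aldehyde carboxylate 12 (not isolated), via hydroxy acid 13 (not isolated)
Conditions: KOH (4 equiv), NaBH4 (2 equiv), EtOH/H2O, 0 °C → rt, N2; then 2 M HCl to pH 1, rt
Reagents that add atoms: KOH, [K+].[OH-] (the hydroxide oxygen enters the carboxylate and can remain as the lactone carbonyl oxygen after ring closure)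
Why: Hydroxide saponifies the acyloxy-acetal (pseudo-ester), which opens the ring, expels l-menthoxide and unmasks the C5 aldehyde beside an unreactive carboxylate; NaBH4 reduces that aldehyde as it forms (chemoselective carbonyl reduction), and acidification closes the five-membered lactone by intramolecular esterification (5-exo-trig), with C3 and C4 expected to keep their trans (3R,4R) configuration because the aldehyde is trapped faster than it can enolise.

Compound list
1 | syringaldehyde (4-hydroxy-3,5-dimethoxybenzaldehyde) | COc1cc(C=O)cc(OC)c1O | starting material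
2 | benzyl bromide | BrCc1ccccc1 | starting material
3 | 4-benzyloxy-3,5-dimethoxybenzaldehyde | COc1cc(C=O)cc(OC)c1OCc1ccccc1 | intermediate
4 | propane-1,3-dithiol | SCCCS | starting material
5 | 2-(4-benzyloxy-3,5-dimethoxyphenyl)-1,3-dithiane | COc1cc(C2SCCCS2)cc(OC)c1OCc1ccccc1 | intermediate
6 | (5R)-5-{[(1R,2S,5R)-2-isopropyl-5-methylcyclohexyl]oxy}furan-2(5H)-one, (5R)-5-(l-menthyloxy)furan-2(5H)-one | O=C1C=C[C@H](O[C@@H]2C[C@H](C)CC[C@H]2C(C)C)O1 | starting material
7 | 3,4,5-trimethoxybenzyl bromide | COc1cc(CBr)cc(OC)c1OC | starting material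
8 | 2-(4-benzyloxy-3,5-dimethoxyphenyl)-2-lithio-1,3-dithiane (lithiated dithiane) | [Li]C1(SCCCS1)c1cc(OC)c(OCc2ccccc2)c(OC)c1 | intermediate
9 | lithium (4R,5R)-4-[2-(4-benzyloxy-3,5-dimethoxyphenyl)-1,3-dithian-2-yl]-5-(l-menthyloxy)-4,5-dihydrofuran-2-olate (lithium enolate) | COc1cc(C2(SCCCS2)[C@H]2[C@H](O[C@@H]3C[C@H](C)CC[C@H]3C(C)C)OC(O[Li])=C2)cc(OC)c1OCc1ccccc1 | intermediate
10 | (3R,4R,5R)-4-[2-(4-benzyloxy-3,5-dimethoxyphenyl)-1,3-dithian-2-yl]-5-(l-menthyloxy)-3-(3,4,5-trimethoxybenzyl)dihydrofuran-2(3H)-one, all-trans | COc1cc(C2(SCCCS2)[C@H]2[C@H](O[C@@H]3C[C@H](C)CC[C@H]3C(C)C)OC(=O)[C@@H]2Cc2cc(OC)c(OC)c(OC)c2)cc(OC)c1OCc1ccccc1 | intermediate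
11 | (3R,4R,5R)-4-(4-hydroxy-3,5-dimethoxybenzyl)-5-(l-menthyloxy)-3-(3,4,5-trimethoxybenzyl)dihydrofuran-2(3H)-one, all-trans | COc1cc(C[C@H]2[C@H](O[C@@H]3C[C@H](C)CC[C@H]3C(C)C)OC(=O)[C@@H]2Cc2cc(OC)c(OC)c(OC)c2)cc(OC)c1O | intermediate
12 | dipotassium salt (carboxylate and phenoxide) of (2R,3R)-3-formyl-4-(4-hydroxy-3,5-dimethoxyphenyl)-2-(3,4,5-trimethoxybenzyl)butanoic acid (aldehyde carboxylate) | COc1cc(C[C@@H](C=O)[C@@H](Cc2cc(OC)c(OC)c(OC)c2)C(=O)[O-])cc(OC)c1[O-].[K+].[K+] | intermediate
13 | (2R,3R)-4-hydroxy-3-(4-hydroxy-3,5-dimethoxybenzyl)-2-(3,4,5-trimethoxybenzyl)butanoic acid (hydroxy acid) | COc1cc(C[C@@H](CO)[C@@H](Cc2cc(OC)c(OC)c(OC)c2)C(=O)O)cc(OC)c1O | intermediate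
14 | (3R,4R)-4-(4-hydroxy-3,5-dimethoxybenzyl)-3-(3,4,5-trimethoxybenzyl)dihydrofuran-2(3H)-one | COc1cc(C[C@H]2COC(=O)[C@@H]2Cc2cc(OC)c(OC)c(OC)c2)cc(OC)c1O | target

Total step count: 5
Longest linear sequence: 5 steps (1 → 3 → 5 → 10 → 11 → 14)

Steps most likely to fail

Step 3. The hindered enolate may be trapped incompletely, so that it is merely protonated on work-up. Some 1,2-addition to the lactone carbonyl or alkylation of unreacted dithiane anion may also compete. Fallback: the three-component coupling is split into two operations, setting out from 5 and 6. Lithiation of 5 (n-BuLi, THF, −78 → −20 °C), addition of 6 at −78 °C and a cold quench with aq NH4Cl should give the conjugate adduct (4R,5R)-4-[2-(4-benzyloxy-3,5-dimethoxyphenyl)-1,3-dithian-2-yl]-5-(l-menthyloxy)dihydrofuran-2(3H)-one F1, which can be purified. Deprotonation with LiN(i-Pr)2 (THF, −78 °C) then regenerates enolate 9 free of any excess dithiane anion, and alkylation with 7 and DMPU (−78 → 0 °C) returns to the route at 10.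

Step 4. Hydrogenolysis of the benzyl ether may lag behind desulfurisation, because the nickel surface is progressively sulfided, leaving the phenol only partly freed. Fallback: the two hydrogenolyses are separated, setting out from 10. Desulfurisation with acetone-deactivated Raney Ni in EtOH at rt to 50 °C without added H2 should give mainly (3R,4R,5R)-4-(4-benzyloxy-3,5-dimethoxybenzyl)-5-(l-menthyloxy)-3-(3,4,5-trimethoxybenzyl)dihydrofuran-2(3H)-one F2; any 11 formed alongside is simply carried along. The sulfur-free material is then debenzylated over palladium (H2 1 atm, 10% Pd/C, EtOAc/EtOH, rt), which rejoins the route at 11.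

Step 5. The transient aldehyde may enolise in KOH before it is reduced, which would epimerise C4 and erode the trans relationship and the diastereomeric purity. Ring opening of the hindered acetal-lactone may also be slow. Fallback: the acetal is cleaved under acid before any base is used, setting out from 11. Hydrolysis (1 M HCl, dioxane/H2O, 50 °C) releases l-menthol and should give the lactol (3R,4R)-5-hydroxy-4-(4-hydroxy-3,5-dimethoxybenzyl)-3-(3,4,5-trimethoxybenzyl)dihydrofuran-2(3H)-one F3, as both C5 epimers in equilibrium with the aldehyde acid. NaBH4 in EtOH at 0 °C without added hydroxide then reduces the ring-opened aldehyde, and acidification (2 M HCl) closes the lactone, returning to the route at 14.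

Further compounds
F1 | step 3 | (4R,5R)-4-[2-(4-benzyloxy-3,5-dimethoxyphenyl)-1,3-dithian-2-yl]-5-(l-menthyloxy)dihydrofuran-2(3H)-one | COc1cc(C2(SCCCS2)[C@H]2[C@H](O[C@@H]3C[C@H](C)CC[C@H]3C(C)C)OC(=O)C2)cc(OC)c1OCc1ccccc1
F2 | step 4 | (3R,4R,5R)-4-(4-benzyloxy-3,5-dimethoxybenzyl)-5-(l-menthyloxy)-3-(3,4,5-trimethoxybenzyl)dihydrofuran-2(3H)-one | COc1cc(C[C@H]2[C@H](O[C@@H]3C[C@H](C)CC[C@H]3C(C)C)OC(=O)[C@@H]2Cc2cc(OC)c(OC)c(OC)c2)cc(OC)c1OCc1ccccc1
F3 | step 5 | (3R,4R)-5-hydroxy-4-(4-hydroxy-3,5-dimethoxybenzyl)-3-(3,4,5-trimethoxybenzyl)dihydrofuran-2(3H)-one (both C5 epimers) | COc1cc(C[C@H]2C(O)OC(=O)[C@@H]2Cc2cc(OC)c(OC)c(OC)c2)cc(OC)c1O
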